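**Retrosynthetic overview**

1. Core locants: hexahydro-2H-furo[3,2-b]pyran-5-one (O1, C2, C3, C3a, O4, C5, C6, C7, C7a), side chain C1′–C5′. The oxolane ring O1–C2–C3–C3a–C7a is all-cis, and its oxygen is flanked by C2 and C7a, each bonded to an O-bearing ring carbon (C3, C3a). This is the pattern of a furan (O1, C2, C7a, with C7 and C1′ as its β-carbons) that has added a cis-enediol across its α-positions. C2–C3 and C3a–C7a are therefore made by an endo Diels–Alder reaction of furan with vinylene carbonate, whose carbonyl carbon is the future lactone carbon C5.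
2. The C7=C1′ bridge of the meso 7-oxanorbornene is opened by enantioselective ring-opening cross-metathesis with the side-chain alkene. This frees the oxolane, fixes the absolute configuration, forms E-C1′=C2′, and leaves a vinyl group (C7=C6) on C7a.
3. Wacker oxidation gives the C7 methyl ketone. Its enolate (C6) takes the carbonate carbonyl from O3a/O3 (C5–C6 bond, δ-lactone), and ketone reduction gives 7-OH.
4. The side-chain alkene comes from methyl (R)-lactate: Felkin–Anh vinyl addition, benzoylation, desilylation, acetylation.
5. Ring order: 7-oxanorbornene with fused dioxolanone (contains the latent oxolane) first, then the free oxolane by ring opening, then the δ-lactone last.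

Key step: step 1

Remark: the locants of line 1 are used for the corresponding atoms of all intermediates. The antipode of the chiral metathesis catalyst in step 7 is assumed to be chosen in a test reaction, since both antipodes are accessible.

**Route**

Step 1
Reactants: 1 furan; 2 vinylene carbonate
Product: 3 meso endo adduct, (3aR,4S,7R,7aS)-3a,4,7,7a-tetrahydro-4,7-epoxy-1,3-benzodioxol-2-one (carbonate ring syn to the C=C bridge)
Conditions: furan (5 equiv), neat, sealed tube, 120 °C (or CH2Cl2, 12 kbar, rt); endo isomer separated by crystallisation/chromatography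
Reagents that add atoms: none
Why: Concerted suprafacial [4+2] cycloaddition (Diels–Alder) of furan with the cis-locked enediol equivalent vinylene carbonate, a known thermal reaction of exactly this pair. It closes the six-membered carbocycle of a 7-oxabicyclo[2.2.1]heptene by cycloaddition (both σ-bonds on one diene face, no exo/endo-trig cyclisation involved) and thereby completes the five-membered ring O1–C2–C3–C3a–C7a. C2 and C7a are cis because both bonds form on the same furan face; C3 and C3a are cis because the dienophile is a cyclic Z-alkene; their endo relation to the C7=C1′ bridge (all four oxolane substituents cis) comes from endo approach of the carbonate under the diene. The selectivity needed is endo over exo, which the substrate does not enforce: the endo adduct should be the kinetic one, so the reaction is run at the lowest effective temperature or under pressure, the endo isomer is separated, and the exo isomer is returned to 1 and 2 by thermal cycloreversion. Regiochemistry and absolute configuration need no control here because both partners are symmetric and 3 is meso. All atoms of both partners stay in the target, and the carbonate carbon becomes C5.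

Step 2
Reactants: 4 methyl (R)-lactate
Product: 5 methyl (2R)-2-[(tert-butyldimethylsilyl)oxy]propanoate
Conditions: TBSCl, imidazole, DMF, 0 °C → rt
Reagents that add atoms: tert-butyldimethylsilyl chloride, CC(C)(C)[Si](C)(C)Cl
Why: Imidazole-promoted silylation of a secondary alcohol; the stereocentre is not involved.

Step 3
Reactants: 5
Product: 7 (3S,4R)-4-[(tert-butyldimethylsilyl)oxy]pent-1-en-3-ol, via (R)-2-silyloxypropanal 6 (not isolated)
Conditions: DIBAL-H (1.05 equiv), CH2Cl2, −78 °C; then CH2=CHMgBr, −78 → 0 °C; sat. aq. NH4Cl, aq. potassium sodium tartrate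
Reagents that add atoms: vinylmagnesium bromide, C=C[Mg]Br
Why: One-pot semi-reduction of the ester and Grignard addition avoids isolating the epimerisable aldehyde; the non-chelating silyloxy group should direct the vinyl nucleophile by Felkin–Anh control to the 3,4-anti (3S) alcohol, and the minor syn epimer is removed by chromatography.

Step 4
Reactants: 7
Product: 8 (3S,4R)-4-[(tert-butyldimethylsilyl)oxy]pent-1-en-3-yl benzoate
Conditions: BzCl, pyridine, DMAP (cat.), CH2Cl2, 0 °C → rt
Reagents that add atoms: benzoyl chloride, O=C(Cl)c1ccccc1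
Why: DMAP-catalysed O-acylation of the secondary allylic alcohol, with retention at C3′.

Step 5
Reactants: 8
Product: 9 (3S,4R)-4-hydroxypent-1-en-3-yl benzoate
Conditions: HF·pyridine, THF/pyridine, 0 °C → rt
Reagents that add atoms: none
Why: Fluoride cleavage of the Si–O bond under acidic, non-basic conditions, which should suppress 1,2-benzoyl migration to the freed hydroxyl.

Step 6
Reactants: 9
Product: 10 (3S,4R)-4-(acetyloxy)pent-1-en-3-yl benzoate
Conditions: Ac2O, pyridine, DMAP (cat.), CH2Cl2, 0 °C
Reagents that add atoms: acetic anhydride, CC(=O)OC(C)=O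
Why: Standard acetylation of a secondary alcohol; no stereocentre is touched.

Step 7
Reactants: 3; 10
Product: 11 (3aS,4R,6S,6aR)-4-ethenyl-6-[(1E,3S,4R)-4-(acetyloxy)-3-(benzoyloxy)pent-1-en-1-yl]tetrahydrofuro[3,4-d][1,3]dioxol-2-one (all four ring substituents cis)
Conditions: 3 (1 equiv), 10 (2 equiv, excess recovered), chiral bidentate NHC–aryloxide Ru carbene (5 mol %), THF, 22 °C
Reagents that add atoms: none
Why: Ru-catalysed asymmetric ring-opening cross-metathesis of a strained meso 7-oxanorbornene with a terminal alkene: strain release makes ring opening irreversible, the chiral Ru alkylidene selects one of the two enantiotopic alkene carbons (this fixes the absolute configuration of C2, C3, C3a and C7a without creating a new stereocentre), the α-branched alkylidene should favour the E-alkene, and the CH2 of 10 caps the other terminus as the vinyl group.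

Step 8
Reactants: 11
Product: 12 (3aR,4S,6S,6aR)-4-acetyl-6-[(1E,3S,4R)-4-(acetyloxy)-3-(benzoyloxy)pent-1-en-1-yl]tetrahydrofuro[3,4-d][1,3]dioxol-2-one
Conditions: Pd(Quinox)Cl2 (5 mol %), AgSbF6 (12 mol %), aq. TBHP, CH2Cl2, 0 °C → rt
Reagents that add atoms: tert-butyl hydroperoxide, CC(C)(C)OO
Why: Wacker–Tsuji oxidation with a catalyst system that gives methyl ketones (Markovnikov) from terminal alkenes bearing an allylic oxygen without touching the adjacent stereocentre; the internal, ester-flanked E-alkene should be much less reactive.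

Step 9
Reactants: 12
Product: 13 (1E,3S,4R)-4-(acetyloxy)-1-[(2S,3R,3aR,7aS)-3-hydroxy-5,7-dioxohexahydro-2H-furo[3,2-b]pyran-2-yl]pent-1-en-3-yl benzoate
Conditions: LiHMDS (1.1 equiv), THF, −78 → −20 °C; then cold 1 M HCl
Reagents that add atoms: none
Why: Intramolecular Claisen (Dieckmann-type) C-acylation of the kinetic methyl enolate by the cis-disposed cyclic carbonate (6-exo-trig, the same type as the carbonate route to 4-hydroxycoumarins): the tetrahedral intermediate should expel the O3 alkoxide to give the six- rather than the seven-membered lactone, and that alkoxide deprotonates the β-keto lactone, which drives the isomerisation and shields C7a from epimerisation.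

Step 10
Reactants: 13
Product: 14 target, (1E,3S,4R)-4-(acetyloxy)-1-[(2S,3R,3aR,7R,7aR)-3,7-dihydroxy-5-oxohexahydro-2H-furo[3,2-b]pyran-2-yl]pent-1-en-3-yl benzoate
Conditions: NaBH4, CeCl3·7H2O, MeOH/THF, −40 °C; AcOH quench
Reagents that add atoms: none
Why: Hydride reduction of the keto tautomer from the convex face of the cis-fused bicycle, anti to the C7a–O1 bond (Felkin–Anh) and away from the oxolane ring, should set (7R)-OH cis to O1; esters and lactone are inert to borohydride at this temperature.

**Compound list**

1 | furan | c1ccoc1 | starting material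
2 | vinylene carbonate (1,3-dioxol-2-one) | O=C1OC=CO1 | starting material
3 | meso endo adduct, (3aR,4S,7R,7aS)-3a,4,7,7a-tetrahydro-4,7-epoxy-1,3-benzodioxol-2-one | C1=C[C@H]2O[C@@H]1[C@H]1OC(=O)O[C@@H]21 | intermediate
4 | methyl (R)-lactate | C[C@@H](O)C(=O)OC | starting material
5 | methyl (2R)-2-[(tert-butyldimethylsilyl)oxy]propanoate | CC(C)(C)[Si](C)(C)O[C@H](C)C(=O)OC | intermediate
6 | (2R)-2-[(tert-butyldimethylsilyl)oxy]propanal | CC(C)(C)[Si](C)(C)O[C@H](C)C=O | intermediate
7 | (3S,4R)-4-[(tert-butyldimethylsilyl)oxy]pent-1-en-3-ol | CC(C)(C)[Si](C)(C)O[C@H](C)[C@H](C=C)O | intermediate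
8 | (3S,4R)-4-[(tert-butyldimethylsilyl)oxy]pent-1-en-3-yl benzoate | CC(C)(C)[Si](C)(C)O[C@H](C)[C@H](C=C)OC(=O)c1ccccc1 | intermediate
9 | (3S,4R)-4-hydroxypent-1-en-3-yl benzoate | O[C@H](C)[C@H](C=C)OC(=O)c1ccccc1 | intermediate
10 | (3S,4R)-4-(acetyloxy)pent-1-en-3-yl benzoate | CC(=O)O[C@H](C)[C@H](C=C)OC(=O)c1ccccc1 | intermediate
11 | (3aS,4R,6S,6aR)-4-ethenyl-6-[(1E,3S,4R)-4-(acetyloxy)-3-(benzoyloxy)pent-1-en-1-yl]tetrahydrofuro[3,4-d][1,3]dioxol-2-one | CC(=O)O[C@H](C)[C@H](/C=C/[C@@H]1O[C@H](C=C)[C@@H]2OC(=O)O[C@H]12)OC(=O)c1ccccc1 | intermediate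
12 | (3aR,4S,6S,6aR)-4-acetyl-6-[(1E,3S,4R)-4-(acetyloxy)-3-(benzoyloxy)pent-1-en-1-yl]tetrahydrofuro[3,4-d][1,3]dioxol-2-one | CC(=O)O[C@H](C)[C@H](/C=C/[C@@H]1O[C@H](C(C)=O)[C@@H]2OC(=O)O[C@H]12)OC(=O)c1ccccc1 | intermediate
13 | (1E,3S,4R)-4-(acetyloxy)-1-[(2S,3R,3aR,7aS)-3-hydroxy-5,7-dioxohexahydro-2H-furo[3,2-b]pyran-2-yl]pent-1-en-3-yl benzoate | CC(=O)O[C@H](C)[C@H](/C=C/[C@@H]1O[C@H]2[C@H](OC(=O)CC2=O)[C@@H]1O)OC(=O)c1ccccc1 | intermediate
14 | (1E,3S,4R)-4-(acetyloxy)-1-[(2S,3R,3aR,7R,7aR)-3,7-dihydroxy-5-oxohexahydro-2H-furo[3,2-b]pyran-2-yl]pent-1-en-3-yl benzoate (CNP0230210.1) | CC(=O)O[C@H](C)[C@H](/C=C/[C@@H]1O[C@H]2[C@H](OC(=O)C[C@H]2O)[C@@H]1O)OC(=O)c1ccccc1 | target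

**Step count and risks**

Total step count: 10. Longest linear sequence: 9 steps (4 → 14, steps 2–10); the core branch from furan is 5 steps (1, 7–10).

Steps most likely to fail:

1. Step 7. What may go wrong: poor discrimination between the two enantiotopic alkene carbons by the chiral Ru alkylidene (which would give the diastereomer with the mirror-image oxolane core), erosion of E-selectivity, and ring-opening oligomerisation. The fallback sets out from 2 and comes back at 12, so step 8 is bypassed as well. Vinylene carbonate 2 is heated with commercial 3-methylfuran (Cc1ccoc1); the endo adduct forms as a racemate, and the required enantiomer endo-5-methyl-3a,4,7,7a-tetrahydro-4,7-epoxy-1,3-benzodioxol-2-one F1 is collected by preparative chromatography on a chiral phase. Ozonolysis (O3, CH2Cl2, −78 °C; Me2S) cleaves the trisubstituted bridge alkene to all-cis 4-acetyl-6-formyltetrahydrofuro[3,4-d][1,3]dioxol-2-one F2. Aldehyde-selective Takai methylenation (CH2I2, Zn, Ti(Oi-Pr)4, THF) then gives all-cis 4-acetyl-6-ethenyltetrahydrofuro[3,4-d][1,3]dioxol-2-one F3. Cross-metathesis of F3 with 10 (Ru–NHC catalyst, CH2Cl2, 40 °C) should give the E-alkene 12.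

2. Step 9. What may go wrong: proton transfer to the C7a enolate followed by β-elimination of the O3a carbonate oxygen, or attack of base or enolate on the side-chain acetate and benzoate. The fallback sets out from 12 and comes back at 13. The kinetic enolate is trapped as it forms (LiHMDS added to 12 and TMSCl, THF, −78 °C) to give the trimethylsilyl enol ether of 12, the 4-[1-(trimethylsilyloxy)ethenyl] analogue F4, which is purified. A stoichiometric anhydrous fluoride source (TASF, THF, −40 °C) then releases the enolate regiospecifically in the absence of amide base, and the same acyl transfer followed by mild acidic work-up gives 13.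

3. Step 8. What may go wrong: Pd(II)-induced 1,3-transposition of the allylic benzoate across C1′=C2′, or oxidation at the terminal carbon to the aldehyde. The fallback sets out from 11 and comes back at 12. Mukaiyama hydration of the terminal alkene (Co(acac)2 cat., PhSiH3, O2, i-PrOH, rt) gives the 4-(1-hydroxyethyl) analogue of 11 as a mixture of carbinol epimers F5, and oxidation with the periodinane DMP (CH2Cl2, NaHCO3) converges both epimers on 12.

Further compounds
F1 | step 7 | endo-5-methyl-3a,4,7,7a-tetrahydro-4,7-epoxy-1,3-benzodioxol-2-one (enantiomer collected after resolution) | C1=C(C)[C@H]2O[C@@H]1[C@H]1OC(=O)O[C@@H]21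
F2 | step 7 | all-cis 4-acetyl-6-formyltetrahydrofuro[3,4-d][1,3]dioxol-2-one | O=C[C@@H]1O[C@H](C(C)=O)[C@@H]2OC(=O)O[C@H]12
F3 | step 7 | all-cis 4-acetyl-6-ethenyltetrahydrofuro[3,4-d][1,3]dioxol-2-one | C=C[C@@H]1O[C@H](C(C)=O)[C@@H]2OC(=O)O[C@H]12
F4 | step 9 | trimethylsilyl enol ether of 12, 4-[1-(trimethylsilyloxy)ethenyl] analogue | CC(=O)O[C@H](C)[C@H](/C=C/[C@@H]1O[C@H](C(=C)O[Si](C)(C)C)[C@@H]2OC(=O)O[C@H]12)OC(=O)c1ccccc1
F5 | step 8 | 4-(1-hydroxyethyl) analogue of 11 (carbinol epimers) | CC(=O)O[C@H](C)[C@H](/C=C/[C@@H]1O[C@H](C(C)O)[C@@H]2OC(=O)O[C@H]12)OC(=O)c1ccccc1
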